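Atom labels: ring C1 (carries the side chain), C2 (angelate carbon), C3 (ketone), C4/C5 (epoxide), C6; side chain C7(=C14H2)–C8(senecioate). The route rests on making the ring bond C1–C2 by an intramolecular carbonyl-ene reaction of the citronellal-to-isopulegol kind. In one operation the formyl carbon C2 of an open-chain aldehyde bonds to C1 of its (E)-C1=C7 alkene while a hydrogen of the C7 methyl passes to oxygen, so the carbocycle, the C2 hydroxyl, the C1 and C2 stereocentres and the exocyclic C7=C14 methylene arise together. The step exploits the homoallylic alcohol array O–C2–C1–C7=C14 on the six-membered ring. The precursor is a farnesane-type 2-silyloxy aldehyde with a (Z)-C4=C5 alkene.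

Key step: step 12

Step 1
Reactants: 1 methyl (4R)-2,2-dimethyl-1,3-dioxolane-4-carboxylate
Product: 3 1-[(4R)-2,2-dimethyl-1,3-dioxolan-4-yl]ethan-1-one, via Weinreb amide 2 (not isolated)
Conditions: MeNH(OMe)·HCl, i-PrMgCl, THF, −20 °C; then MeMgBr, −20 → 0 °C; aq. NH4Cl
Reagents that add atoms: methylmagnesium bromide, C[Mg]Br; N,O-dimethylhydroxylamine hydrochloride, CNOC.Cl (its atoms stay only in intermediate 2)
Why: One-pot Weinreb amide formation and Grignard addition, in which the magnesium chelate of 2 stops the addition at the ketone and the low temperature should keep the α-alkoxy stereocentre intact.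

Step 2
Reactants: 4 5-bromo-2-methylpent-2-ene
Product: 5 (4-methylpent-3-en-1-yl)triphenylphosphonium bromide
Conditions: PPh3, MeCN, reflux
Reagents that add atoms: triphenylphosphine, c1ccc(cc1)P(c1ccccc1)c1ccccc1
Why: SN2 quaternisation of a primary bromide by triphenylphosphine, the standard preparation of a Wittig salt.

Step 3
Reactants: 5 (4-methylpent-3-en-1-yl)triphenylphosphonium bromide; 3 1-[(4R)-2,2-dimethyl-1,3-dioxolan-4-yl]ethan-1-one
Product: 7 (4S)-2,2-dimethyl-4-[(2Z)-6-methylhepta-2,5-dien-2-yl]-1,3-dioxolane, via phosphonium ylide 6 (not isolated)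
Conditions: KHMDS, THF, 0 °C; then 3, −78 °C → rt
Reagents that add atoms: none
Why: Wittig reaction of a non-stabilised ylide with an α-alkoxy methyl ketone, a combination that under salt-free kinetic conditions should give the (Z)-trisubstituted allylic ether (C3 and C6 cis on C4=C5) and leaves the C3 centre untouched.

Step 4
Reactants: 7 (4S)-2,2-dimethyl-4-[(2Z)-6-methylhepta-2,5-dien-2-yl]-1,3-dioxolane
Product: 8 (2E,5Z)-6-[(4S)-2,2-dimethyl-1,3-dioxolan-4-yl]-2-methylhepta-2,5-dien-1-ol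
Conditions: SeO2 (cat.), t-BuOOH, salicylic acid (cat.), CH2Cl2, rt
Reagents that add atoms: tert-butyl hydroperoxide, CC(C)(C)OO (net oxygen source); selenium dioxide, O=[Se]=O (carries the oxygen)
Why: Riley allylic oxidation (ene reaction, then [2,3]-shift) should hydroxylate the (E)-methyl of the terminal isopropylidene group, because the C4=C5 alkene is deactivated by the allylic dioxolane oxygen, as in the terminal oxidation of geranyl acetate; any enal already formed converges in step 5.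

Step 5
Reactants: 8 (2E,5Z)-6-[(4S)-2,2-dimethyl-1,3-dioxolan-4-yl]-2-methylhepta-2,5-dien-1-ol
Product: 9 (2E,5Z)-6-[(4S)-2,2-dimethyl-1,3-dioxolan-4-yl]-2-methylhepta-2,5-dienal
Conditions: TEMPO (cat.), PhI(OAc)2, CH2Cl2, rt
Reagents that add atoms: none
Why: Oxoammonium (TEMPO) oxidation of a primary allylic alcohol stops at the aldehyde and should leave the acetonide, both alkenes and the (E) geometry alone.

Step 6
Reactants: 9 (2E,5Z)-6-[(4S)-2,2-dimethyl-1,3-dioxolan-4-yl]-2-methylhepta-2,5-dienal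
Product: 10 (4S,5E,8Z)-9-[(4S)-2,2-dimethyl-1,3-dioxolan-4-yl]-5-methyldeca-1,5,8-trien-4-ol
Conditions: (S)-BINOL (20 mol%), Ti(OiPr)4 (10 mol%), 4 Å MS, allylSnBu3, CH2Cl2, −20 °C
Reagents that add atoms: allyltributylstannane, C=CC[Sn](CCCC)(CCCC)CCCC
Why: Keck asymmetric allylation, in which the (S)-BINOL titanium Lewis acid directs allyl transfer to the Si face of the aldehyde and so sets C8 as (S) under catalyst control, the remote dioxolane centre being too far away to interfere.

Step 7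
Reactants: 10 (4S,5E,8Z)-9-[(4S)-2,2-dimethyl-1,3-dioxolan-4-yl]-5-methyldeca-1,5,8-trien-4-ol
Product: 11 (5S,6E,9Z)-10-[(4S)-2,2-dimethyl-1,3-dioxolan-4-yl]-2,6-dimethylundeca-2,6,9-trien-5-ol
Conditions: second-generation Grubbs catalyst (5 mol%), 2-methylbut-2-ene/CH2Cl2, rt
Reagents that add atoms: 2-methylbut-2-ene, CC=C(C)C
Why: Olefin cross-metathesis of the monosubstituted alkene with excess 2-methylbut-2-ene installs the prenyl terminus, the trisubstituted alkenes of the chain being too hindered to take part.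

Step 8
Reactants: 11 (5S,6E,9Z)-10-[(4S)-2,2-dimethyl-1,3-dioxolan-4-yl]-2,6-dimethylundeca-2,6,9-trien-5-ol
Product: 12 (5S,6E,9Z)-10-[(4S)-2,2-dimethyl-1,3-dioxolan-4-yl]-2,6-dimethylundeca-2,6,9-trien-5-yl 3-methylbut-2-enoate
Conditions: 3-methylbut-2-enoic acid, DCC, DMAP (cat.), CH2Cl2, 0 °C → rt
Reagents that add atoms: 3-methylbut-2-enoic acid, CC(C)=CC(=O)O
Why: Steglich esterification of the secondary allylic alcohol, which proceeds at oxygen with retention at C8.

Step 9
Reactants: 12 (5S,6E,9Z)-10-[(4S)-2,2-dimethyl-1,3-dioxolan-4-yl]-2,6-dimethylundeca-2,6,9-trien-5-yl 3-methylbut-2-enoate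
Product: 13 (5S,6E,9Z,11S)-11,12-dihydroxy-2,6,10-trimethyldodeca-2,6,9-trien-5-yl 3-methylbut-2-enoate
Conditions: AcOH/H2O/THF (3:1:1), 40 °C
Reagents that add atoms: none
Why: Acid hydrolysis of the isopropylidene acetal under conditions mild enough for the allylic ester and the skipped diene.

Step 10
Reactants: 13 (5S,6E,9Z,11S)-11,12-dihydroxy-2,6,10-trimethyldodeca-2,6,9-trien-5-yl 3-methylbut-2-enoate
Product: 14 (5S,6E,9Z,11S)-2,6,10-trimethyl-11,12-bis(triethylsilyloxy)dodeca-2,6,9-trien-5-yl 3-methylbut-2-enoate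
Conditions: Et3SiCl, imidazole, DMF, 0 °C → rt
Reagents that add atoms: chlorotriethylsilane, CC[Si](Cl)(CC)CC
Why: Silylation of both hydroxyls as triethylsilyl ethers, chosen because the primary one can be oxidised directly in the next step.

Step 11
Reactants: 14 (5S,6E,9Z,11S)-2,6,10-trimethyl-11,12-bis(triethylsilyloxy)dodeca-2,6,9-trien-5-yl 3-methylbut-2-enoate
Product: 15 (5S,6E,9Z,11S)-2,6,10-trimethyl-12-oxo-11-(triethylsilyloxy)dodeca-2,6,9-trien-5-yl 3-methylbut-2-enoate
Conditions: (COCl)2, DMSO, CH2Cl2, −78 → −40 °C; then i-Pr2NEt, −78 → −20 °C; used crude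
Reagents that add atoms: none
Why: Swern oxidation of a primary triethylsilyl ether, which the chlorosulfonium reagent cleaves and oxidises in place while the secondary silyl ether survives; the hindered base and cold work-up are meant to keep the α-silyloxy β,γ-unsaturated aldehyde from epimerising or moving into conjugation.

Step 12
Reactants: 15 (5S,6E,9Z,11S)-2,6,10-trimethyl-12-oxo-11-(triethylsilyloxy)dodeca-2,6,9-trien-5-yl 3-methylbut-2-enoate
Product: 16 (3S)-2-[(1R,5S,6S)-6-hydroxy-4-methyl-5-(triethylsilyloxy)cyclohex-3-en-1-yl]-6-methylhepta-1,5-dien-3-yl 3-methylbut-2-enoate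
Conditions: Me2AlCl (2.2 equiv), CH2Cl2, −78 → −40 °C
Reagents that add atoms: none
Why: The aluminium-activated formyl carbon C2 is attacked by C1 of the (E)-C1=C7 alkene while a hydrogen of the C7 methyl passes to the carbonyl oxygen through a six-centre transition state, and methane loss from the resulting aluminium alkoxide makes the closure irreversible. The closest known reaction is the Me2AlCl-promoted intramolecular carbonyl-ene cyclisation of citronellal to isopulegol. The six-membered carbocycle closes in the exo mode with respect to both π bonds, the carbonyl oxygen and C7 remaining outside the ring. C1 and C2 are controlled by the C3 stereocentre and the alkene geometry: in the chair-like transition state the C3 silyloxy group sits pseudoaxial (no A(1,2) strain with the C4 methyl, anti to the C=O dipole), the C7 substituent is equatorial, and since the (E)-alkene holds the methyl cis to C6 only an axial C2–O can reach its hydrogen, which puts the new hydroxyl cis to the C1 substituent and trans to C3–O, i.e. (1R,2S) in the atom labels used here. The step needs hydrogen transfer from the methyl group and not from C8–H, and attack by the C1=C7 and not the prenyl alkene; the acyloxy group makes C8–H a poor donor and leaves only the methyl within reach of an axial oxygen, while the prenyl alkene could close only a ten-membered ring.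

Step 13
Reactants: 16 (3S)-2-[(1R,5S,6S)-6-hydroxy-4-methyl-5-(triethylsilyloxy)cyclohex-3-en-1-yl]-6-methylhepta-1,5-dien-3-yl 3-methylbut-2-enoate
Product: 17 (1S,2S,6R)-3-methyl-6-[(3S)-6-methyl-3-(3-methylbut-2-enoyloxy)hepta-1,5-dien-2-yl]-2-(triethylsilyloxy)cyclohex-3-en-1-yl (2Z)-2-methylbut-2-enoate
Conditions: angelic acid, 2,4,6-trichlorobenzoyl chloride, Et3N, toluene, rt; then 16, 75 °C
Reagents that add atoms: angelic acid [(2Z)-2-methylbut-2-enoic acid], C/C=C(/C)C(=O)O
Why: Yamaguchi-type acylation through the mixed 2,4,6-trichlorobenzoic anhydride without DMAP, a protocol chosen for angelates because it avoids the acylpyridinium species that isomerise the (Z)-acid to the tiglate.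

Step 14
Reactants: 17 (1S,2S,6R)-3-methyl-6-[(3S)-6-methyl-3-(3-methylbut-2-enoyloxy)hepta-1,5-dien-2-yl]-2-(triethylsilyloxy)cyclohex-3-en-1-yl (2Z)-2-methylbut-2-enoate
Product: 18 (1S,2S,6R)-2-hydroxy-3-methyl-6-[(3S)-6-methyl-3-(3-methylbut-2-enoyloxy)hepta-1,5-dien-2-yl]cyclohex-3-en-1-yl (2Z)-2-methylbut-2-enoate
Conditions: HF·pyridine, pyridine, THF, 0 °C
Reagents that add atoms: none
Why: Fluoride cleavage of the secondary triethylsilyl ether under buffered conditions that should leave both esters in place, the trans-diaxial arrangement of C2–O and C3–O disfavouring acyl migration.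

Step 15
Reactants: 18 (1S,2S,6R)-2-hydroxy-3-methyl-6-[(3S)-6-methyl-3-(3-methylbut-2-enoyloxy)hepta-1,5-dien-2-yl]cyclohex-3-en-1-yl (2Z)-2-methylbut-2-enoate
Product: 19 (1R,2R,3S,4R,6S)-2-hydroxy-1-methyl-4-[(3S)-6-methyl-3-(3-methylbut-2-enoyloxy)hepta-1,5-dien-2-yl]-7-oxabicyclo[4.1.0]heptan-3-yl (2Z)-2-methylbut-2-enoate (epoxide cis to the C3 hydroxyl, trans to the angelate and the side chain)
Conditions: VO(acac)2 (5 mol%), t-BuOOH (decane), CH2Cl2, 0 °C → rt
Reagents that add atoms: tert-butyl hydroperoxide, CC(C)(C)OO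
Why: Hydroxyl-directed epoxidation of the cyclic allylic alcohol through a vanadium alkoxide–peroxide complex should deliver oxygen to the C4=C5 face that carries the C3 hydroxyl, anti to the C1 and C2 substituents, which sets C4 and C5 and spares the three alkenes that have no neighbouring hydroxyl.

Step 16
Reactants: 19 (1R,2R,3S,4R,6S)-2-hydroxy-1-methyl-4-[(3S)-6-methyl-3-(3-methylbut-2-enoyloxy)hepta-1,5-dien-2-yl]-7-oxabicyclo[4.1.0]heptan-3-yl (2Z)-2-methylbut-2-enoate
Product: 20 (1S,3S,4R,6S)-1-methyl-4-[(3S)-6-methyl-3-(3-methylbut-2-enoyloxy)hepta-1,5-dien-2-yl]-2-oxo-7-oxabicyclo[4.1.0]heptan-3-yl (2Z)-2-methylbut-2-enoate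
Conditions: Dess–Martin periodinane, pyridine, CH2Cl2, 0 °C → rt
Reagents that add atoms: none
Why: Dess–Martin oxidation of the secondary alcohol to the α,β-epoxy ketone under near-neutral conditions, so that the C2 centre next to the new ketone should not epimerise.

Compound list
1 | methyl (4R)-2,2-dimethyl-1,3-dioxolane-4-carboxylate | CC1(C)OC[C@@H](O1)C(=O)OC | starting material
2 | (4R)-N-methoxy-N,2,2-trimethyl-1,3-dioxolane-4-carboxamide (Weinreb amide) | CC1(C)OC[C@@H](O1)C(=O)N(C)OC | intermediate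
3 | 1-[(4R)-2,2-dimethyl-1,3-dioxolan-4-yl]ethan-1-one | CC1(C)OC[C@@H](O1)C(C)=O | intermediate
4 | 5-bromo-2-methylpent-2-ene | CC(C)=CCCBr | starting material
5 | (4-methylpent-3-en-1-yl)triphenylphosphonium bromide | CC(C)=CCC[P+](c1ccccc1)(c1ccccc1)c1ccccc1.[Br-] | intermediate
6 | (4-methylpent-3-en-1-ylidene)triphenylphosphorane (ylide) | CC(C)=CCC=P(c1ccccc1)(c1ccccc1)c1ccccc1 | intermediate
7 | (4S)-2,2-dimethyl-4-[(2Z)-6-methylhepta-2,5-dien-2-yl]-1,3-dioxolane | CC1(C)OC[C@@H](O1)/C(C)=C\CC=C(C)C | intermediate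
8 | (2E,5Z)-6-[(4S)-2,2-dimethyl-1,3-dioxolan-4-yl]-2-methylhepta-2,5-dien-1-ol | CC1(C)OC[C@@H](O1)/C(C)=C\C/C=C(C)/CO | intermediate
9 | (2E,5Z)-6-[(4S)-2,2-dimethyl-1,3-dioxolan-4-yl]-2-methylhepta-2,5-dienal | CC1(C)OC[C@@H](O1)/C(C)=C\C/C=C(C)/C=O | intermediate
10 | (4S,5E,8Z)-9-[(4S)-2,2-dimethyl-1,3-dioxolan-4-yl]-5-methyldeca-1,5,8-trien-4-ol | CC1(C)OC[C@@H](O1)/C(C)=C\C/C=C(C)/[C@@H](O)CC=C | intermediate
11 | (5S,6E,9Z)-10-[(4S)-2,2-dimethyl-1,3-dioxolan-4-yl]-2,6-dimethylundeca-2,6,9-trien-5-ol | CC1(C)OC[C@@H](O1)/C(C)=C\C/C=C(C)/[C@@H](O)CC=C(C)C | intermediate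
12 | (5S,6E,9Z)-10-[(4S)-2,2-dimethyl-1,3-dioxolan-4-yl]-2,6-dimethylundeca-2,6,9-trien-5-yl 3-methylbut-2-enoate | CC1(C)OC[C@@H](O1)/C(C)=C\C/C=C(C)/[C@@H](OC(=O)C=C(C)C)CC=C(C)C | intermediate
13 | (5S,6E,9Z,11S)-11,12-dihydroxy-2,6,10-trimethyldodeca-2,6,9-trien-5-yl 3-methylbut-2-enoate | OC[C@@H](O)/C(C)=C\C/C=C(C)/[C@@H](OC(=O)C=C(C)C)CC=C(C)C | intermediate
14 | (5S,6E,9Z,11S)-2,6,10-trimethyl-11,12-bis(triethylsilyloxy)dodeca-2,6,9-trien-5-yl 3-methylbut-2-enoate | CC[Si](CC)(CC)OC[C@@H](O[Si](CC)(CC)CC)/C(C)=C\C/C=C(C)/[C@@H](OC(=O)C=C(C)C)CC=C(C)C | intermediate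
15 | (5S,6E,9Z,11S)-2,6,10-trimethyl-12-oxo-11-(triethylsilyloxy)dodeca-2,6,9-trien-5-yl 3-methylbut-2-enoate | O=C[C@@H](O[Si](CC)(CC)CC)/C(C)=C\C/C=C(C)/[C@@H](OC(=O)C=C(C)C)CC=C(C)C | intermediate
16 | (3S)-2-[(1R,5S,6S)-6-hydroxy-4-methyl-5-(triethylsilyloxy)cyclohex-3-en-1-yl]-6-methylhepta-1,5-dien-3-yl 3-methylbut-2-enoate | C=C([C@H](CC=C(C)C)OC(=O)C=C(C)C)[C@H]1CC=C(C)[C@H](O[Si](CC)(CC)CC)[C@H]1O | intermediate
17 | (1S,2S,6R)-3-methyl-6-[(3S)-6-methyl-3-(3-methylbut-2-enoyloxy)hepta-1,5-dien-2-yl]-2-(triethylsilyloxy)cyclohex-3-en-1-yl (2Z)-2-methylbut-2-enoate | C=C([C@H](CC=C(C)C)OC(=O)C=C(C)C)[C@H]1CC=C(C)[C@H](O[Si](CC)(CC)CC)[C@H]1OC(=O)/C(C)=C\C | intermediate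
18 | (1S,2S,6R)-2-hydroxy-3-methyl-6-[(3S)-6-methyl-3-(3-methylbut-2-enoyloxy)hepta-1,5-dien-2-yl]cyclohex-3-en-1-yl (2Z)-2-methylbut-2-enoate | C=C([C@H](CC=C(C)C)OC(=O)C=C(C)C)[C@H]1CC=C(C)[C@H](O)[C@H]1OC(=O)/C(C)=C\C | intermediate
19 | (1R,2R,3S,4R,6S)-2-hydroxy-1-methyl-4-[(3S)-6-methyl-3-(3-methylbut-2-enoyloxy)hepta-1,5-dien-2-yl]-7-oxabicyclo[4.1.0]heptan-3-yl (2Z)-2-methylbut-2-enoate | C=C([C@H](CC=C(C)C)OC(=O)C=C(C)C)[C@H]1C[C@@H]2O[C@]2(C)[C@H](O)[C@H]1OC(=O)/C(C)=C\C | intermediate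
20 | (1S,3S,4R,6S)-1-methyl-4-[(3S)-6-methyl-3-(3-methylbut-2-enoyloxy)hepta-1,5-dien-2-yl]-2-oxo-7-oxabicyclo[4.1.0]heptan-3-yl (2Z)-2-methylbut-2-enoate (CNP0414062.1) | C=C([C@H](CC=C(C)C)OC(=O)C=C(C)C)[C@H]1C[C@@H]2O[C@]2(C)C(=O)[C@H]1OC(=O)/C(C)=C\C | target

Total step count: 16.
Longest linear sequence: 15 steps (4 → 5 → 7 → … → 20, steps 2 to 16; the branch from 1 through step 1 is equally long).

Steps most likely to fail

Step 12. The ring may close through the open pathway with an equatorial carbonyl oxygen (stepwise addition followed by proton loss, or chelation of the Lewis acid between the formyl and silyloxy oxygens). That pathway gives the wrong configuration at C2. The fallback sets out from 15 and moves the control of C2 from the cyclisation to an SN2 inversion. The cyclisation would be steered on purpose to the equatorial alcohol with a Lewis acid that favours the stepwise course (ZnBr2, CH2Cl2, 0 °C), which should give (3S)-2-[(1R,5S,6R)-6-hydroxy-4-methyl-5-(triethylsilyloxy)cyclohex-3-en-1-yl]-6-methylhepta-1,5-dien-3-yl 3-methylbut-2-enoate F1. A Mitsunobu esterification of F1 with angelic acid (PPh3, DIAD, toluene, 0 °C → rt) then inverts C2 while it installs the ester, and the route is rejoined at 17.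

Step 11. The amine base of the Swern oxidation may deprotonate C3 of the α-silyloxy β,γ-unsaturated aldehyde, with loss of configuration at C3 or migration of the C4=C5 alkene into conjugation. The fallback sets out from 14 and avoids an amine base in the oxidation. Selective methanolysis of the primary silyl ether (PPTS, MeOH/CH2Cl2, −10 °C) should give (5S,6E,9Z,11S)-12-hydroxy-2,6,10-trimethyl-11-(triethylsilyloxy)dodeca-2,6,9-trien-5-yl 3-methylbut-2-enoate F2. Oxidation of this isolated alcohol with Dess–Martin periodinane alone (CH2Cl2, 0 °C) then leads back to 15.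

Step 13. Acylation of the hindered axial hydroxyl may be slow enough for the activated angeloyl unit to isomerise to the (E)-configured tiglate. The fallback sets out from 16 and builds the (Z)-alkene on the substrate instead of transferring it. Steglich esterification with 2-[bis(2,2,2-trifluoroethoxy)phosphoryl]propanoic acid (DCC, DMAP, CH2Cl2) should give (1S,2S,6R)-3-methyl-6-[(3S)-6-methyl-3-(3-methylbut-2-enoyloxy)hepta-1,5-dien-2-yl]-2-(triethylsilyloxy)cyclohex-3-en-1-yl 2-[bis(2,2,2-trifluoroethoxy)phosphoryl]propanoate F3, as a mixture at the phosphonate carbon. A Still–Gennari olefination with acetaldehyde (KHMDS, 18-crown-6, THF, −78 °C) then forms the (Z)-2-methylbut-2-enoate and rejoins the route at 17.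

Further compounds
F1 | step 12 | (3S)-2-[(1R,5S,6R)-6-hydroxy-4-methyl-5-(triethylsilyloxy)cyclohex-3-en-1-yl]-6-methylhepta-1,5-dien-3-yl 3-methylbut-2-enoate | C=C([C@H](CC=C(C)C)OC(=O)C=C(C)C)[C@H]1CC=C(C)[C@H](O[Si](CC)(CC)CC)[C@@H]1O
F2 | step 11 | (5S,6E,9Z,11S)-12-hydroxy-2,6,10-trimethyl-11-(triethylsilyloxy)dodeca-2,6,9-trien-5-yl 3-methylbut-2-enoate | OC[C@@H](O[Si](CC)(CC)CC)/C(C)=C\C/C=C(C)/[C@@H](OC(=O)C=C(C)C)CC=C(C)C
F3 | step 13 | (1S,2S,6R)-3-methyl-6-[(3S)-6-methyl-3-(3-methylbut-2-enoyloxy)hepta-1,5-dien-2-yl]-2-(triethylsilyloxy)cyclohex-3-en-1-yl 2-[bis(2,2,2-trifluoroethoxy)phosphoryl]propanoate | C=C([C@H](CC=C(C)C)OC(=O)C=C(C)C)[C@H]1CC=C(C)[C@H](O[Si](CC)(CC)CC)[C@H]1OC(=O)C(C)P(=O)(OCC(F)(F)F)OCC(F)(F)F
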